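**Plan**
- Retrosynthesis: the two phenolic MOM ethers are cut last. Ring C is then cut at C2–C3 and O1–C8a in one stroke, which divides the target into ring B aldehyde 10 and ring A enol silane 18. Aldehyde 10 is cut at the aryl–geranyl bond and 18 at the aryl–acetyl bond.
- Forward: ring B comes from 2-bromoisovanillin (acetal, MOM ether, arylcopper geranylation, acetal hydrolysis). Ring A comes from 1-fluoro-3,5-dimethoxybenzene (acylation, ortho-demethylation, MOM ether, enol silane). Ring C is closed last by a formal [4+2] annulation: asymmetric Mukaiyama aldol, then fluoride-relayed SNAr in the same flask.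
- Enabling feature: the C4 ketone lies between the C3 methylene and the C4a–C8a edge of ring A. With fluorine on C8a, the unit C3=C4(OSiMe3)–C4a=C8a–F is a benzo-fused Danishefsky-type diene. The ketone makes C3 nucleophilic and activates C8a for addition–elimination, and the 5- and 7-oxygens are meta to C8a and do not deactivate it.
- Stereochemistry: the only stereocentre, C2 (S), is set by the chiral boron catalyst in the aldol stage (Si-face attack on the aldehyde) and carried through the SNAr stage, where the C2–O bond is not broken. The final deprotection is acidic, so base-induced ring opening to the chalcone cannot scramble it. The (E)-double bond is brought in with geranyl bromide.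

Key step: step 9

Assumption: the (R)-tryptophan-derived oxazaborolidinone is taken to expose the Si face of the bound aldehyde (its antipode the Re face). This sense is to be confirmed on a small scale, and the antipodal catalyst is used if it proves opposite. Compounds 1, 6 and 11 are taken as commercially available.

**Step 1**
Reactants: 1 2-bromo-3-hydroxy-4-methoxybenzaldehyde; 2 ethane-1,2-diol
Product: 3 2-bromo-3-(1,3-dioxolan-2-yl)-6-methoxyphenol
Conditions: TsOH·H2O (cat.), toluene, reflux, Dean–Stark
Reagents that add atoms: ethane-1,2-diol 2, OCCO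
Why: Acid-catalysed acetalisation with azeotropic removal of water masks the aldehyde as a 1,3-dioxolane that tolerates the later organolithium step, and the free phenol does not interfere.

**Step 2**
Reactants: 3 2-bromo-3-(1,3-dioxolan-2-yl)-6-methoxyphenol; 4 chloromethyl methyl ether
Product: 5 2-[2-bromo-4-methoxy-3-(methoxymethoxy)phenyl]-1,3-dioxolane
Conditions: MOMCl, iPr2NEt, CH2Cl2, 0 → 23 °C
Reagents that add atoms: chloromethyl methyl ether 4, COCCl
Why: O-alkylation of the phenol with the reactive α-chloro ether under amine base (Williamson-type MOM protection) gives an ether that is stable to n-BuLi and helps to chelate the aryl metal of step 3, while the acetal is inert to base.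

**Step 3**
Reactants: 5 2-[2-bromo-4-methoxy-3-(methoxymethoxy)phenyl]-1,3-dioxolane; 6 geranyl bromide
Product: 9 2-{2-[(2E)-3,7-dimethylocta-2,6-dien-1-yl]-4-methoxy-3-(methoxymethoxy)phenyl}-1,3-dioxolane, via aryllithium 7 (not isolated), via arylcopper 8 (not isolated)
Conditions: n-BuLi, THF, –78 °C; CuBr·SMe2, –78 → –40 °C; geranyl bromide, –78 → 0 °C
Reagents that add atoms: geranyl bromide 6, BrC/C=C(\C)CCC=C(C)C
Why: Bromine–lithium exchange at –78 °C outruns any deprotonation and gives an aryllithium held by the flanking acetal and MOM oxygens; transmetalation to the arylcopper and SN2 allylation of the primary allylic bromide should join the arene to C1 of the geranyl unit with the (E)-double bond untouched, attack at the γ-carbon being disfavoured because it would put a quaternary carbon next to a di-ortho-substituted arene.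

**Step 4**
Reactants: 9 2-{2-[(2E)-3,7-dimethylocta-2,6-dien-1-yl]-4-methoxy-3-(methoxymethoxy)phenyl}-1,3-dioxolane
Product: 10 2-[(2E)-3,7-dimethylocta-2,6-dien-1-yl]-4-methoxy-3-(methoxymethoxy)benzaldehyde
Conditions: PPTS (cat.), acetone–H2O, 50 °C
Reagents that add atoms: water, O
Why: Acetal hydrolysis under mild acid catalysis: the aryl dioxolane, whose oxocarbenium ion is stabilised by the para methoxy group, is cleaved much faster than the aryl MOM ether, and the pyridinium salt does not protonate the trisubstituted alkenes.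

**Step 5**
Reactants: 11 1-fluoro-3,5-dimethoxybenzene; 12 acetyl chloride
Product: 13 1-(2-fluoro-4,6-dimethoxyphenyl)ethan-1-one
Conditions: AcCl, AlCl3, CH2Cl2, –10 → 0 °C
Reagents that add atoms: acetyl chloride 12, CC(=O)Cl
Why: Friedel–Crafts acylation at the position para to one methoxy group and ortho to the other, flanked by the small fluorine, is favoured over the more hindered position between the two methoxy groups, and any regioisomer is removed by crystallisation or chromatography.

**Step 6**
Reactants: 13 1-(2-fluoro-4,6-dimethoxyphenyl)ethan-1-one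
Product: 14 1-(2-fluoro-6-hydroxy-4-methoxyphenyl)ethan-1-one
Conditions: BCl3, CH2Cl2, –78 → 0 °C; aq. work-up
Reagents that add atoms: none
Why: Chelation-controlled ether cleavage: BCl3 binds the ketone oxygen and removes only the methyl of the ortho methoxy group through a six-membered boron chelate, leaving the para methoxy group and the C–F bond intact.

**Step 7**
Reactants: 14 1-(2-fluoro-6-hydroxy-4-methoxyphenyl)ethan-1-one; 4 chloromethyl methyl ether
Product: 15 1-[2-fluoro-4-methoxy-6-(methoxymethoxy)phenyl]ethan-1-one
Conditions: MOMCl, iPr2NEt, CH2Cl2, 0 → 23 °C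
Reagents that add atoms: chloromethyl methyl ether 4, COCCl
Why: MOM protection of the hydrogen-bonded phenol by O-alkylation gives an ether that, unlike a phenoxide or a silyl ether, survives the fluoride stage of step 9 without deactivating ring A towards SNAr, and that leaves in the same final operation as the ring B MOM group.

**Step 8**
Reactants: 15 1-[2-fluoro-4-methoxy-6-(methoxymethoxy)phenyl]ethan-1-one; 16 chlorotrimethylsilane
Product: 18 ({1-[2-fluoro-4-methoxy-6-(methoxymethoxy)phenyl]ethenyl}oxy)trimethylsilane, via lithium enolate 17 (not isolated)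
Conditions: LiN(SiMe3)2, THF, –78 °C; Me3SiCl, –78 → 0 °C; non-aqueous work-up (pentane, filtration)
Reagents that add atoms: chlorotrimethylsilane 16, C[Si](C)(C)Cl
Why: Kinetic deprotonation of the methyl ketone, its only enolisable position, by the hindered amide base (too weak to metalate the arene next to fluorine) and O-silylation of the lithium enolate give the enol silane.

**Step 9**
Reactants: 18 ({1-[2-fluoro-4-methoxy-6-(methoxymethoxy)phenyl]ethenyl}oxy)trimethylsilane; 10 2-[(2E)-3,7-dimethylocta-2,6-dien-1-yl]-4-methoxy-3-(methoxymethoxy)benzaldehyde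
Product: 20 (2S)-2-{2-[(2E)-3,7-dimethylocta-2,6-dien-1-yl]-4-methoxy-3-(methoxymethoxy)phenyl}-7-methoxy-5-(methoxymethoxy)-2,3-dihydro-4H-chromen-4-one, via silyl aldol ether 19 (not isolated)
Conditions: 10 (1.1 equiv), (4R)-2-butyl-4-(indol-3-ylmethyl)-3-tosyl-1,3,2-oxazaborolidin-5-one (20 mol%), EtCN, –78 °C; then Bu4N[Ph3SiF2] (0.4 equiv), DMF, –78 → 23 °C; pH 7 buffer
Reagents that add atoms: none
Why: The oxazaborolidinone binds the formyl oxygen of 10 and shields one face, so that the terminal carbon of enol silane 18 adds to the Si face through an open transition state (catalytic asymmetric Mukaiyama aldol) and silyl transfer gives the (S)-configured silyl ether 19 with the C2–C3 bond in place. Fluoride then cleaves the O–Si bond, the alkoxide adds to C8a of ring A (ipso to fluorine, ortho to the C4 ketone) and the Meisenheimer intermediate expels fluoride, which desilylates the next molecule, so that O1–C8a forms without a stoichiometric base. The closest known reaction types are the aldol–dihydropyranone annulation of Danishefsky-type dienes with aldehydes under this class of catalyst, of which 18 is the benzo-fused analogue, and the fluoride-mediated SNAr etherification of silyl ethers with ketone-activated aryl fluorides. Ring C closes in a 6-endo-trig addition–elimination at the C4a=C8a bond of the vinylogous acyl fluoride. The only new stereocentre, C2, is set by the catalyst in the aldol stage and is kept in the SNAr stage, in which the C2–O bond is not touched. The step needs facial selectivity at the aldehyde, secured by the catalyst, and ring closure faster than retro-aldol or elimination to the chalcone, secured by the ortho ketone that activates C8a, by the 5- and 7-oxygens standing meta to C8a and by the low basicity of the fluoride relay.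

**Step 10**
Reactants: 20 (2S)-2-{2-[(2E)-3,7-dimethylocta-2,6-dien-1-yl]-4-methoxy-3-(methoxymethoxy)phenyl}-7-methoxy-5-(methoxymethoxy)-2,3-dihydro-4H-chromen-4-one
Product: 21 (2S)-2-{2-[(2E)-3,7-dimethylocta-2,6-dien-1-yl]-3-hydroxy-4-methoxyphenyl}-5-hydroxy-7-methoxy-2,3-dihydro-4H-chromen-4-one
Conditions: 3 M aq. HCl, MeOH–THF, 40 °C
Reagents that add atoms: none
Why: Acid-catalysed solvolysis of both aryl MOM ethers (acetal cleavage, the 5-O-MOM group assisted by the peri carbonyl) frees the two phenols without base, so that C2 cannot be scrambled by ring opening to the chalcone, and at this acidity and temperature the geranyl alkenes should stay unprotonated.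

**Compound list**
1 | 2-bromo-3-hydroxy-4-methoxybenzaldehyde (2-bromoisovanillin) | O=Cc1ccc(OC)c(O)c1Br | starting material
2 | ethane-1,2-diol | OCCO | starting material
3 | 2-bromo-3-(1,3-dioxolan-2-yl)-6-methoxyphenol | Oc1c(OC)ccc(C2OCCO2)c1Br | intermediate
4 | chloromethyl methyl ether (MOMCl) | COCCl | starting material
5 | 2-[2-bromo-4-methoxy-3-(methoxymethoxy)phenyl]-1,3-dioxolane | COCOc1c(OC)ccc(C2OCCO2)c1Br | intermediate
6 | geranyl bromide, (2E)-1-bromo-3,7-dimethylocta-2,6-diene | BrC/C=C(\C)CCC=C(C)C | starting material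
7 | [6-(1,3-dioxolan-2-yl)-3-methoxy-2-(methoxymethoxy)phenyl]lithium | COCOc1c(OC)ccc(C2OCCO2)c1[Li] | intermediate
8 | [6-(1,3-dioxolan-2-yl)-3-methoxy-2-(methoxymethoxy)phenyl]copper | COCOc1c(OC)ccc(C2OCCO2)c1[Cu] | intermediate
9 | 2-{2-[(2E)-3,7-dimethylocta-2,6-dien-1-yl]-4-methoxy-3-(methoxymethoxy)phenyl}-1,3-dioxolane | COCOc1c(OC)ccc(C2OCCO2)c1C/C=C(\C)CCC=C(C)C | intermediate
10 | 2-[(2E)-3,7-dimethylocta-2,6-dien-1-yl]-4-methoxy-3-(methoxymethoxy)benzaldehyde | COCOc1c(OC)ccc(C=O)c1C/C=C(\C)CCC=C(C)C | intermediate
11 | 1-fluoro-3,5-dimethoxybenzene | COc1cc(F)cc(OC)c1 | starting material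
12 | acetyl chloride | CC(=O)Cl | starting material
13 | 1-(2-fluoro-4,6-dimethoxyphenyl)ethan-1-one | CC(=O)c1c(F)cc(OC)cc1OC | intermediate
14 | 1-(2-fluoro-6-hydroxy-4-methoxyphenyl)ethan-1-one | CC(=O)c1c(F)cc(OC)cc1O | intermediate
15 | 1-[2-fluoro-4-methoxy-6-(methoxymethoxy)phenyl]ethan-1-one | CC(=O)c1c(F)cc(OC)cc1OCOC | intermediate
16 | chlorotrimethylsilane | C[Si](C)(C)Cl | starting material
17 | lithium 1-[2-fluoro-4-methoxy-6-(methoxymethoxy)phenyl]ethen-1-olate | [Li]OC(=C)c1c(F)cc(OC)cc1OCOC | intermediate
18 | ({1-[2-fluoro-4-methoxy-6-(methoxymethoxy)phenyl]ethenyl}oxy)trimethylsilane | C=C(O[Si](C)(C)C)c1c(F)cc(OC)cc1OCOC | intermediate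
19 | (3S)-3-{2-[(2E)-3,7-dimethylocta-2,6-dien-1-yl]-4-methoxy-3-(methoxymethoxy)phenyl}-1-[2-fluoro-4-methoxy-6-(methoxymethoxy)phenyl]-3-[(trimethylsilyl)oxy]propan-1-one | C[Si](C)(C)O[C@H](c1ccc(OC)c(OCOC)c1C/C=C(\C)CCC=C(C)C)CC(=O)c1c(F)cc(OC)cc1OCOC | intermediate
20 | (2S)-2-{2-[(2E)-3,7-dimethylocta-2,6-dien-1-yl]-4-methoxy-3-(methoxymethoxy)phenyl}-7-methoxy-5-(methoxymethoxy)-2,3-dihydro-4H-chromen-4-one | COc1cc(OCOC)c2c(c1)O[C@H](c1ccc(OC)c(OCOC)c1C/C=C(\C)CCC=C(C)C)CC2=O | intermediate
21 | (2S)-2-{2-[(2E)-3,7-dimethylocta-2,6-dien-1-yl]-3-hydroxy-4-methoxyphenyl}-5-hydroxy-7-methoxy-2,3-dihydro-4H-chromen-4-one | COc1cc(O)c2c(c1)O[C@H](c1ccc(OC)c(O)c1C/C=C(\C)CCC=C(C)C)CC2=O | target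

**Step count**
Total: 10 steps. Longest linear sequence: 6 steps (steps 1–4, 9, 10; the ring A branch, steps 5–8, 9, 10, is equally long).

**Steps most likely to fail**

1. Step 9. The hindered, electron-rich aldehyde may react slowly or with insufficient facial selectivity in the aldol stage. In the fluoride stage, retro-aldol cleavage or elimination to the chalcone may outrun ring closure, and prolonged contact with fluoride may erode the configuration by reversible ring opening. Fallback, from 15 and 10 back to 20:
   - Claisen–Schmidt condensation of 15 with 10 (KOH, EtOH, 0 → 23 °C) should give the chalcone (2E)-3-{2-[(2E)-3,7-dimethylocta-2,6-dien-1-yl]-4-methoxy-3-(methoxymethoxy)phenyl}-1-[2-fluoro-4-methoxy-6-(methoxymethoxy)phenyl]prop-2-en-1-one F1.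
   - Juliá–Colonna epoxidation (poly-D-leucine, urea·H2O2, DBU, THF) should give the trans-(2S,3R)-epoxy ketone F2. Poly-D-leucine is chosen as the antipode of the polymer that gives (2R,3S)-chalcone oxide, and the nucleophilic peroxide leaves the geranyl alkenes alone.
   - SmI2 (THF–MeOH, –90 °C) should cleave the Cα–O bond to the (3S)-β-hydroxy ketone F3.
   - K2CO3 in DMF at 23 °C should then close ring C by intramolecular SNAr, and the route is rejoined at 20.

2. Step 3. The arylcopper may attack the γ-carbon of the allylic bromide, may be butylated by the 1-bromobutane formed in the exchange, or may couple slowly at the doubly ortho-flanked carbon. Fallback, from 5 back to 9: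
   - Bromine–lithium exchange (n-BuLi, THF, –78 °C) and quench with B(OMe)3, then aq. NH4Cl, should give [6-(1,3-dioxolan-2-yl)-3-methoxy-2-(methoxymethoxy)phenyl]boronic acid F4.
   - Pd(PPh3)4-catalysed allyl–aryl coupling of F4 with geranyl bromide 6 (K2CO3, THF–H2O, 50 °C) should give 9. The aryl group is delivered to the unsubstituted terminus of the allylpalladium intermediate, with the (E)-geometry kept.

3. Step 10. The freed 3'-hydroxyl may add to the neighbouring geranyl double bond under acid (chroman formation), or the less labile ring B ether may cleave incompletely. Fallback, from 20 to 21, without protic acid: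
   - Me3SiOTf and 2,2'-bipyridyl (MeCN, 0 °C) should exchange both aryl MOM ethers for silyl ethers and give the bis(trimethylsilyl) ether (2S)-2-{2-[(2E)-3,7-dimethylocta-2,6-dien-1-yl]-4-methoxy-3-[(trimethylsilyl)oxy]phenyl}-7-methoxy-5-[(trimethylsilyl)oxy]-2,3-dihydro-4H-chromen-4-one F5.
   - Water at 23 °C should then hydrolyse F5 to 21 under near-neutral conditions.

**Further compounds**
F1 | step 9 | (2E)-3-{2-[(2E)-3,7-dimethylocta-2,6-dien-1-yl]-4-methoxy-3-(methoxymethoxy)phenyl}-1-[2-fluoro-4-methoxy-6-(methoxymethoxy)phenyl]prop-2-en-1-one | COCOc1cc(OC)cc(F)c1C(=O)/C=C/c1ccc(OC)c(OCOC)c1C/C=C(\C)CCC=C(C)C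
F2 | step 9 | [(2S,3R)-3-{2-[(2E)-3,7-dimethylocta-2,6-dien-1-yl]-4-methoxy-3-(methoxymethoxy)phenyl}oxiran-2-yl][2-fluoro-4-methoxy-6-(methoxymethoxy)phenyl]methanone | O1[C@H](c2ccc(OC)c(OCOC)c2C/C=C(\C)CCC=C(C)C)[C@H]1C(=O)c1c(F)cc(OC)cc1OCOC
F3 | step 9 | (3S)-3-{2-[(2E)-3,7-dimethylocta-2,6-dien-1-yl]-4-methoxy-3-(methoxymethoxy)phenyl}-1-[2-fluoro-4-methoxy-6-(methoxymethoxy)phenyl]-3-hydroxypropan-1-one | O[C@H](c1ccc(OC)c(OCOC)c1C/C=C(\C)CCC=C(C)C)CC(=O)c1c(F)cc(OC)cc1OCOC
F4 | step 3 | [6-(1,3-dioxolan-2-yl)-3-methoxy-2-(methoxymethoxy)phenyl]boronic acid | COCOc1c(OC)ccc(C2OCCO2)c1B(O)O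
F5 | step 10 | (2S)-2-{2-[(2E)-3,7-dimethylocta-2,6-dien-1-yl]-4-methoxy-3-[(trimethylsilyl)oxy]phenyl}-7-methoxy-5-[(trimethylsilyl)oxy]-2,3-dihydro-4H-chromen-4-one | COc1cc(O[Si](C)(C)C)c2c(c1)O[C@H](c1ccc(OC)c(O[Si](C)(C)C)c1C/C=C(\C)CCC=C(C)C)CC2=O
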